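Compound numbers are those of the steps and of the compound list below.

## Analysis of the target

Target 14 is built on one oxolane ring, O1 and C2 to C5, with no other ring apart from its two arenes. C2 and C5 each carry a 4-hydroxy-3,5-dimethoxyphenyl (syringyl) ring, and C3 and C4 each carry a hydroxymethyl group. All four ring carbons are stereocentres, (2R,3S,4S,5R). Every pair of neighbouring substituents is trans, so the two aryl groups are also trans across O1, and a twofold axis through O1 and the midpoint of C3–C4 leaves only two independent stereocentres. The delicate part is the pair of benzylic ether bonds C2–O1 and C5–O1, each para to a free phenol. Acid (benzylic cation), hot base (quinone methide) or a hydrogenation catalyst can break them and scramble C2 and C5, and the electron-rich phenols are easily oxidised. The synthesis is hard because a 2,5-trans diaryl arrangement must be combined with a defined absolute configuration. C2 and C5 bear no acidic hydrogen and cannot be corrected once set, while C3 and C4 can be adjusted only while they carry carbonyl groups. The strategy reads C2–O1–C5, with its two aryl groups, as a diaryl carbonyl ylide, and C3–C4, with its two trans one-carbon arms, as a fumaric diester. Both fragments are symmetric, so joining them raises no question of regiochemistry, and syringaldehyde 1 supplies both arenes with their oxygen pattern in place.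

## Retrosynthetic reasoning

**14 to 13.** The two phenolic O–benzyl bonds are cut first. The free p-hydroxybenzylic ethers of 14 tolerate neither acid nor strong base, so the phenols are released last, by neutral hydrogenolysis. The forward step must cleave the aryl benzyl ethers while leaving the ring benzylic C–O bonds intact.

**13 to 12.** The two hydroxymethyl groups are traced back to ester carbonyls on C3 and C4. This puts C3–C4 at the oxidation level of an activated alkene partner. The same hydride reduction that makes the primary alcohols also removes the lactate-derived ester groups, so no separate auxiliary cleavage is needed.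

**12 to 7 and 10, through 11.** The bonds C2–C3 and C4–C5 are cut. Cutting the ring C–O bonds instead would leave an open chain with four stereocentres still to be made. Cutting C3–C4 would leave C2 and C5 to be set afterwards by an uncontrolled trapping event. The chosen cut gives two symmetric halves, and each stereochemical relation comes from a geometric feature of a precursor:

- the E geometry of fumarate 10 gives the 3,4-trans relation;
- the exo,endo geometry of ylide 11 gives the 2,5-trans relation, and that geometry follows from conrotatory opening of the cis-oxirane 7;
- the less hindered approach, with each ester away from the neighbouring aryl group, gives the all-trans ring;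
- the stereocentres of 10 make the two all-trans adducts diastereomers, so that 12 can be obtained as a single stereoisomer.

The forward reaction must open the C–C bond of 7 without breaking a C–O bond, capture 11 before it rotates, and distinguish the two faces of 10.

**10 to 8 and 9.** The two acyl–oxygen bonds are cut. One twofold acylation joins two molecules of the chiral alcohol 9 to the diacid chloride 8 without touching the stereocentre of 9.

**7 to 6.** The two C–O bonds of the oxirane are cut. A neutral, stereospecific oxygen-atom transfer to the (Z)-alkene 6 gives the cis-oxirane, which is too acid-sensitive to be made with an acidic oxidant.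

**6 to 4 and 2, through 5.** The C=C bond is cut. Both halves come from the same aldehyde 2, one of them as the phosphonium salt 4, and a kinetically controlled Wittig reaction through ylide 5 has to deliver the Z geometry.

**4 to 3 to 2 to 1.** The C–P bond, the benzylic C–H bond (aldehyde reduction) and the O–benzyl bond are cut in turn, which ends at syringaldehyde 1.

## Alternatives that were turned down

**Alternative 1:** The four C–C bonds that complete the two benzene rings are cut, in each ring the two bonds between the CH carbons and the methoxy-bearing carbons, so both syringyl rings are made last. In the forward key step the bis(vinamidinium) salt A2, an oxolane with a vinamidinium unit on C2 and on C5, condenses under a strong alkoxide base with two molecules of 1,3-dimethoxyacetone A3. Each ketone closes one phenol ring by (3+3) annulation, and the product is the bis(triisopropylsilyl) ether A1 of the target.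

- For: no phenol needs protection and the 1,2,3-oxygen pattern is fixed by the ketone. The four stereocentres are in place before the arenes exist, so the last C–C bond-forming step has no stereoselectivity to achieve, and no benzylic ether meets a hydrogenation catalyst. On these two points it is stronger than the chosen route.
- Against: the annulation solves none of the stereochemical problem, because A2 is itself an all-trans tetrasubstituted oxolane as demanding as 14. In A2 the ring C–O bonds are allylic to an enamine-type carbon and C2–H and C5–H are activated, so the base threatens ring opening and epimerisation at the centres that cannot be repaired. Four C–C bonds must form cleanly on one molecule with a weakly acidic, self-condensing ketone. Building two syringyl rings from scratch is poor step economy when syringaldehyde 1 provides them.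
- Comparison: the chosen route carries a kinetic stereochemical risk in one step, but it assembles ring and stereocentres from bought arenes in one operation and is several steps shorter.

**Alternative 2:** The cut is made at C3–C4 and at both ring C–O bonds, which returns two identical cinnamoyl units, the sinapoyl imide A5 with a (4S)-4-benzyl-oxazolidinone auxiliary. In the forward direction an iron-based one-electron oxidant (trivalent iron) in a moist organic solvent generates two phenoxyl radicals. These couple at their β-carbons to form C3–C4, and the resulting bis(quinone methide) takes up one oxygen atom from the aqueous medium to form O1–C2 and O1–C5, giving the bis(imide) A4.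

- For: it is by far the shortest plan (auxiliary attachment, coupling, reductive removal), it needs no phenol protection, and it follows the way such lignans arise in nature. The two methoxy groups flanking each phenol block ring coupling, so the β–β mode is favoured. On step count and protecting-group economy it is clearly stronger than the chosen route.
- Against: three stereochemical events are left to weak control. The radical–radical coupling decides the C3/C4 relation and its absolute sense with the auxiliaries three bonds from the reacting carbons. The two oxygen additions to the quinone methides decide C2 and C5 with nothing that enforces the 2,5-trans arrangement. The bis(quinone methide) is also open to Friedel–Crafts attack by the neighbouring electron-rich ring, which would close a new six-membered carbocycle onto that arene, and the free-phenol product stays exposed to the oxidant.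
- Comparison: the chosen route is longer, but each stereochemical relation follows from an alkene or ylide geometry, and the benzyl-protected phenols keep the quinone methide manifold closed.

**Alternative 3:** The bonds C2–aryl and C5–aryl are cut. This leads to the (3S,4S)-bis(acetoxymethyl) bis-acetal A7, a 2,5-dimethoxyoxolane that already holds C3 and C4, and to two molecules of 2,6-dimethoxyphenol A8. In the forward key step a boron-based Lewis acid ionises each acetal carbon in turn and A8 attacks the oxocarbenium ions through its carbon para to the hydroxyl group, giving the diacetate A6 of the target.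

- For: the arene is the cheapest possible and the plan is convergent. Attack anti to the substituent on the neighbouring carbon should give the 2,3-trans and 4,5-trans relations. Because the products are electron-rich benzylic ethers, the Lewis acid can re-ionise them, so the all-trans isomer may accumulate under thermodynamic control. This self-correction at C2 and C5 is a real advantage over the chosen route, where these centres are fixed kinetically.
- Against: enantiopure A7 needs an asymmetric synthesis of its own, so the step count is no lower. The oxocarbenium ion from A7 has an acidic hydrogen on C3 or C4, and loss of both acetal alkoxy groups by elimination aromatises the five-membered ring and wipes out both stereocentres. A8 is also nucleophilic at oxygen and at C3, which both methoxy groups activate, so the regiochemistry of arylation is not assured. The reversibility that helps trans selectivity also opens the ring to a benzylic cation that another molecule of A8 can capture, giving open-chain products with two aryl groups on one carbon.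
- Comparison: the chosen route forms C2 and C5 without any cationic benzylic intermediate and with the aryl groups attached from the start, so neither regiochemistry nor over-arylation arises. In place of thermodynamic correction it offers an outcome tied to orbital symmetry, and diastereomers that can be separated.

Key step: step 7

Assumption: the route is written for the enantiomer of the bis-lactate fumarate 10 whose uncatalysed facial preference leads to 12; the assignment is checked on purified 12 (crystal structure).

## Route

Step 1
Reactants: 1 syringaldehyde (4-hydroxy-3,5-dimethoxybenzaldehyde)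
Product: 2 4-(benzyloxy)-3,5-dimethoxybenzaldehyde
Conditions: BnBr, K2CO3, DMF, 60 °C
Reagents that add atoms: benzyl bromide, BrCc1ccccc1
Why: Williamson ether synthesis; the phenoxide, made more acidic by the para-formyl group, is alkylated by the benzylic bromide despite the two flanking methoxy groups, and the benzyl ether then protects the phenol from base, oxidant and hydride in all later steps.

Step 2
Reactants: 2 4-(benzyloxy)-3,5-dimethoxybenzaldehyde (the portion not reserved for step 4)
Product: 3 [4-(benzyloxy)-3,5-dimethoxyphenyl]methanol
Conditions: NaBH4, MeOH–THF, 0 °C
Reagents that add atoms: none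
Why: Borohydride reduction of an aryl aldehyde to the benzylic alcohol; no other reducible group is present.

Step 3
Reactants: 3 [4-(benzyloxy)-3,5-dimethoxyphenyl]methanol
Product: 4 {[4-(benzyloxy)-3,5-dimethoxyphenyl]methyl}triphenylphosphonium bromide
Conditions: PPh3·HBr, MeCN, reflux
Reagents that add atoms: triphenylphosphine hydrobromide, Br.c1ccc(cc1)P(c1ccccc1)c1ccccc1
Why: Acid-promoted substitution of an electron-rich benzylic alcohol; protonation and loss of water give a stabilised benzylic electrophile that PPh3 captures, so the labile benzylic bromide need not be isolated, and the aryl benzyl ether is stable to this weak acid.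

Step 4
Reactants: 4 {[4-(benzyloxy)-3,5-dimethoxyphenyl]methyl}triphenylphosphonium bromide; 2 4-(benzyloxy)-3,5-dimethoxybenzaldehyde
Product: 6 (Z)-1,2-bis[4-(benzyloxy)-3,5-dimethoxyphenyl]ethene, via phosphonium ylide 5 (not isolated)
Conditions: NaN(SiMe3)2, THF, −78 °C; then 2, −78 °C to rt; chromatography to remove the (E)-isomer
Reagents that add atoms: none
Why: Wittig olefination with a semi-stabilised benzylide under lithium-free conditions at low temperature, where kinetically controlled oxaphosphetane formation should favour the (Z)-alkene; the (E)-isomer is removed by chromatography or crystallisation, and the Z geometry is what later becomes the cis relation in the oxirane.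

Step 5
Reactants: 6 (Z)-1,2-bis[4-(benzyloxy)-3,5-dimethoxyphenyl]ethene
Product: 7 cis-2,3-bis[4-(benzyloxy)-3,5-dimethoxyphenyl]oxirane (meso, 2R,3S)
Conditions: dimethyldioxirane (acetone solution), CH2Cl2, 0 °C; evaporation; filtration through Et3N-deactivated silica
Reagents that add atoms: dimethyldioxirane, CC1(C)OO1
Why: Epoxidation by a dioxirane is a concerted, stereospecific oxygen-atom transfer, so the (Z)-alkene gives only the cis-oxirane; the reagent is neutral and leaves only acetone, which matters because the electron-rich diaryl oxirane would rearrange under the acid a peracid brings, and alkene epoxidation is much faster than oxidation of the benzyl ethers.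

Step 6
Reactants: 8 fumaryl chloride; 9 ethyl lactate (first equivalent), used as whichever enantiomer delivers 12 in step 7
Product: 10 bis(1-ethoxy-1-oxopropan-2-yl) (2E)-but-2-enedioate
Conditions: 9 (2.2 equiv in all), pyridine (2.5 equiv), DMAP (cat.), CH2Cl2, 0 °C to rt
Reagents that add atoms: ethyl lactate (compound 9, second equivalent), CC(O)C(=O)OCC
Why: Twofold O-acylation (nucleophilic acyl substitution under DMAP catalysis) in which each acid chloride group of 8 acylates the secondary hydroxyl of one molecule of 9, so two molecules of 9 are consumed per molecule of 8; the lactate stereocentre is not involved in the bond formation and the E geometry of the diacid chloride is retained.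

Step 7
Reactants: 7 cis-2,3-bis[4-(benzyloxy)-3,5-dimethoxyphenyl]oxirane; 10 bis(1-ethoxy-1-oxopropan-2-yl) (2E)-but-2-enedioate, with both lactate units of the handedness that delivers the (2R,3R,4R,5R) ring
Product: 12 bis(1-ethoxy-1-oxopropan-2-yl) (2R,3R,4R,5R)-2,5-bis[4-(benzyloxy)-3,5-dimethoxyphenyl]oxolane-3,4-dicarboxylate, via carbonyl ylide 11 (not isolated)
Conditions: 10 (3 equiv), mesitylene (degassed, concentrated), 170 °C, sealed tube, base-washed glass; chromatography (excess 10 recovered)
Reagents that add atoms: none
Why: At about 170 °C the carbon–carbon bond of oxirane 7 opens in a thermally allowed four-electron conrotatory electrocyclic reaction, which converts the cis arrangement of the aryl groups into the exo,endo (S-shaped) carbonyl ylide 11; trapping of such thermally generated aryl-oxirane ylides by fumarates is the known 1,3-dipolar cycloaddition on which the step relies. The electron-rich ylide adds to the electron-poor alkene of 10 in a concerted suprafacial (4π+2π) event that forms C2–C3 and C4–C5 together, so the oxolane ring is closed by intermolecular cycloaddition and not by a separate cyclisation. C3 and C4 come out trans because the E geometry of 10 is carried through, and C2 and C5 come out trans because the exo,endo geometry of 11 is carried through. The 2,3 and 4,5 relations are set by the orientation of approach: of the two possible ones, that in which each ester group points away from the aryl group on the neighbouring ylide carbon is the less hindered and gives the all-trans ring. The absolute configuration is decided by which face of 10 reacts; the two lactate esters bias this face through their preferred conformation in the non-polar solvent, and because the two all-trans adducts are diastereomers, 12 is freed from its isomers by chromatography or crystallisation whatever the level of induction. The step needs capture of 11 to be faster than rotation about its C–O bonds (which would leak to 2,5-cis adducts) and faster than C–O heterolysis of 7; an excess of the reactive dipolarophile at high concentration, exclusion of acid and base-washed glass serve this. No Lewis acid such as TiCl4 is added, because it would ionise the benzylic C–O bonds of 7 long before any cycloaddition, and the crude mixture is not treated with base, because the 2,3-cis adduct formed on the same face of 10 has the opposite configuration at C2 and C5 and would epimerise at C3 and C4 to the all-trans ring of the wrong series.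

Step 8
Reactants: 12 bis(1-ethoxy-1-oxopropan-2-yl) (2R,3R,4R,5R)-2,5-bis[4-(benzyloxy)-3,5-dimethoxyphenyl]oxolane-3,4-dicarboxylate
Product: 13 [(2R,3S,4S,5R)-2,5-bis[4-(benzyloxy)-3,5-dimethoxyphenyl]oxolane-3,4-diyl]dimethanol
Conditions: LiAlH4 (excess), THF, 0 °C to rt; aqueous potassium sodium tartrate work-up
Reagents that add atoms: none
Why: Hydride reduction of all four ester groups; the ring carboxylates become hydroxymethyl groups and the auxiliary leaves as water-soluble propane-1,2-diol, reduction is faster than enolisation and the all-trans arrangement is in any case the most stable one at C3 and C4, while C2 and C5 carry no acidic hydrogen (the descriptors at C3 and C4 change from R to S only because the substituent priorities change).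

Step 9
Reactants: 13 [(2R,3S,4S,5R)-2,5-bis[4-(benzyloxy)-3,5-dimethoxyphenyl]oxolane-3,4-diyl]dimethanol
Product: 14 4,4'-[(2R,3S,4S,5R)-3,4-bis(hydroxymethyl)oxolane-2,5-diyl]bis(2,6-dimethoxyphenol)
Conditions: H2 (1 atm), Pd/C, EtOAc–EtOH, rt, stopped as soon as debenzylation is complete
Reagents that add atoms: none
Why: Hydrogenolysis of aryl benzyl ethers over Pd/C, which should be much faster than cleavage of the ring's benzylic dialkyl ether bonds; the neutral medium avoids ionising the p-hydroxybenzylic C–O bonds of the product, so no stereocentre is touched.

## Compound list

1 | syringaldehyde (4-hydroxy-3,5-dimethoxybenzaldehyde) | COc1cc(C=O)cc(OC)c1O | starting material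
2 | 4-(benzyloxy)-3,5-dimethoxybenzaldehyde | COc1cc(C=O)cc(OC)c1OCc1ccccc1 | intermediate
3 | [4-(benzyloxy)-3,5-dimethoxyphenyl]methanol | COc1cc(CO)cc(OC)c1OCc1ccccc1 | intermediate
4 | {[4-(benzyloxy)-3,5-dimethoxyphenyl]methyl}triphenylphosphonium bromide | COc1cc(C[P+](c2ccccc2)(c2ccccc2)c2ccccc2)cc(OC)c1OCc1ccccc1.[Br-] | intermediate
5 | {[4-(benzyloxy)-3,5-dimethoxyphenyl]methylidene}triphenylphosphorane (phosphonium ylide, not isolated) | COc1cc(C=P(c2ccccc2)(c2ccccc2)c2ccccc2)cc(OC)c1OCc1ccccc1 | intermediate
6 | (Z)-1,2-bis[4-(benzyloxy)-3,5-dimethoxyphenyl]ethene | COc1cc(/C=C\c2cc(OC)c(OCc3ccccc3)c(OC)c2)cc(OC)c1OCc1ccccc1 | intermediate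
7 | cis-2,3-bis[4-(benzyloxy)-3,5-dimethoxyphenyl]oxirane (meso, 2R,3S) | COc1cc([C@@H]2O[C@@H]2c2cc(OC)c(OCc3ccccc3)c(OC)c2)cc(OC)c1OCc1ccccc1 | intermediate
8 | fumaryl chloride ((2E)-but-2-enedioyl dichloride) | O=C(Cl)/C=C/C(=O)Cl | starting material
9 | ethyl lactate (ethyl 2-hydroxypropanoate, one enantiomer; the structures of 9, 10, 12 and F7 do not show its hand) | CC(O)C(=O)OCC | starting material
10 | bis(1-ethoxy-1-oxopropan-2-yl) (2E)-but-2-enedioate | CC(OC(=O)/C=C/C(=O)OC(C)C(=O)OCC)C(=O)OCC | intermediate
11 | exo,endo (S-shaped) carbonyl ylide of 7, bis[4-(benzyloxy)-3,5-dimethoxyphenyl]-substituted C–O–C dipole with one aryl group exo and one endo (one resonance form drawn, not isolated) | COc1cc(/C=[O+]/[CH-]c2cc(OC)c(OCc3ccccc3)c(OC)c2)cc(OC)c1OCc1ccccc1 | intermediate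
12 | bis(1-ethoxy-1-oxopropan-2-yl) (2R,3R,4R,5R)-2,5-bis[4-(benzyloxy)-3,5-dimethoxyphenyl]oxolane-3,4-dicarboxylate (all-trans) | COc1cc([C@@H]2O[C@@H](c3cc(OC)c(OCc4ccccc4)c(OC)c3)[C@H](C(=O)OC(C)C(=O)OCC)[C@H]2C(=O)OC(C)C(=O)OCC)cc(OC)c1OCc1ccccc1 | intermediate
13 | [(2R,3S,4S,5R)-2,5-bis[4-(benzyloxy)-3,5-dimethoxyphenyl]oxolane-3,4-diyl]dimethanol (all-trans) | COc1cc([C@@H]2O[C@@H](c3cc(OC)c(OCc4ccccc4)c(OC)c3)[C@H](CO)[C@H]2CO)cc(OC)c1OCc1ccccc1 | intermediate
14 | 4,4'-[(2R,3S,4S,5R)-3,4-bis(hydroxymethyl)oxolane-2,5-diyl]bis(2,6-dimethoxyphenol) (all-trans) | COc1cc([C@@H]2O[C@@H](c3cc(OC)c(O)c(OC)c3)[C@H](CO)[C@H]2CO)cc(OC)c1O | target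

## Step count and least certain steps

Total step count: 9. Longest linear sequence: 8 steps (steps 1 to 5 and 7 to 9, from syringaldehyde 1 to 14); step 6 is a one-step side branch.

**Step 7 (key step).** Three things are most likely to go wrong.

- Facial discrimination on 10 may be weak. The lactate esters are flexible and no Lewis acid can be used, so at 170 °C the two all-trans diastereomers may form in similar amounts, which costs material but not purity.
- The ylide 11 may rotate before capture, which leaks to 2,5-cis adducts.
- Oxirane 7 may open heterolytically at a C–O bond (Meinwald-type rearrangement) on traces of acid.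

The 4-benzyloxy group is flanked by two methoxy groups and is twisted out of conjugation. It therefore gives the ylide termini little extra stabilisation, and the temperature has to be that of a plain diaryl oxirane.

Fallback (sets out from 6, returns at 12): the same exo,endo ylide 11 is generated photochemically at low temperature from the trans-oxirane, since light-driven C–C opening is disrotatory. Olefin 6 is isomerised with catalytic I2 (heptane, daylight) to (E)-1,2-bis[4-(benzyloxy)-3,5-dimethoxyphenyl]ethene F1, which is also the isomer removed in step 4. Epoxidation with dimethyldioxirane as in step 5 gives racemic trans-2,3-bis[4-(benzyloxy)-3,5-dimethoxyphenyl]oxirane F2. Irradiation of F2 (300 nm, quartz, degassed CH2Cl2–methylcyclohexane, −40 °C) in the presence of 10, made from whichever lactate enantiomer delivers the (2R,3R,4R,5R) ring, should give 12. At this temperature the conformational bias of the lactate esters is far more effective and ylide rotation is suppressed.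

**Step 4.** Geometric control in the olefination may be poor. Semi-stabilised benzylides give kinetic Z/E mixtures, and only the (Z)-olefin leads on to the cis-oxirane.

Fallback (sets out from 2, returns at 6): the Z geometry is made by alkyne semi-hydrogenation.

- Aldehyde 2 is homologated with dimethyl (1-diazo-2-oxopropyl)phosphonate (K2CO3, MeOH, rt; Ohira–Bestmann modification of the Seyferth–Gilbert reaction) to 2-(benzyloxy)-5-ethynyl-1,3-dimethoxybenzene F3.
- Purchased 4-bromo-2,6-dimethoxyphenol F4 is benzylated (BnBr, K2CO3, DMF) to 2-(benzyloxy)-5-bromo-1,3-dimethoxybenzene F5.
- Sonogashira coupling of F3 with F5 (PdCl2(PPh3)2, CuI, Et3N, DMF, 80 °C) gives 1,2-bis[4-(benzyloxy)-3,5-dimethoxyphenyl]ethyne F6.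
- Hydrogenation of F6 over Lindlar catalyst (Pd/CaCO3 poisoned with Pb(OAc)2, quinoline, H2 1 atm, EtOAc) gives 6 by syn addition, without touching the benzyl ethers.

**Step 9.** Over-reduction is the risk. Once the benzyl ethers are gone, the ring C2–O1 and C5–O1 bonds are benzylic ethers on very electron-rich rings and may be hydrogenolysed, opening the oxolane.

Fallback (sets out from 12, returns at 14): the order of the last two operations is reversed. Hydrogenolysis of 12 (H2, Pd/C, EtOAc) gives bis(1-ethoxy-1-oxopropan-2-yl) (2R,3R,4R,5R)-2,5-bis(4-hydroxy-3,5-dimethoxyphenyl)oxolane-3,4-dicarboxylate F7. In 12 each ring benzylic C–O bond has an electron-withdrawing ester on the adjacent carbon, which should retard its cleavage, and the lipophilic substrate allows an ester solvent in place of an alcohol. Reduction of F7 with excess LiAlH4 (THF, 0 °C, allowing for the two phenoxides; aqueous potassium sodium tartrate work-up) then gives 14 directly.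

## Further compounds

F1 | step 7 | (E)-1,2-bis[4-(benzyloxy)-3,5-dimethoxyphenyl]ethene | COc1cc(/C=C/c2cc(OC)c(OCc3ccccc3)c(OC)c2)cc(OC)c1OCc1ccccc1
F2 | step 7 | trans-2,3-bis[4-(benzyloxy)-3,5-dimethoxyphenyl]oxirane (racemic; the 2S,3S enantiomer is drawn) | COc1cc([C@@H]2O[C@H]2c2cc(OC)c(OCc3ccccc3)c(OC)c2)cc(OC)c1OCc1ccccc1
F3 | step 4 | 2-(benzyloxy)-5-ethynyl-1,3-dimethoxybenzene | COc1cc(C#C)cc(OC)c1OCc1ccccc1
F4 | step 4 | 4-bromo-2,6-dimethoxyphenol (purchased) | COc1cc(Br)cc(OC)c1O
F5 | step 4 | 2-(benzyloxy)-5-bromo-1,3-dimethoxybenzene | COc1cc(Br)cc(OC)c1OCc1ccccc1
F6 | step 4 | 1,2-bis[4-(benzyloxy)-3,5-dimethoxyphenyl]ethyne | COc1cc(C#Cc2cc(OC)c(OCc3ccccc3)c(OC)c2)cc(OC)c1OCc1ccccc1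
F7 | step 9 | bis(1-ethoxy-1-oxopropan-2-yl) (2R,3R,4R,5R)-2,5-bis(4-hydroxy-3,5-dimethoxyphenyl)oxolane-3,4-dicarboxylate | COc1cc([C@@H]2O[C@@H](c3cc(OC)c(O)c(OC)c3)[C@H](C(=O)OC(C)C(=O)OCC)[C@H]2C(=O)OC(C)C(=O)OCC)cc(OC)c1O
A1 | alternative 1 | bis(triisopropylsilyl) ether of the target: 4,4'-[(2R,3S,4S,5R)-3,4-bis{[tri(propan-2-yl)silyl]oxymethyl}oxolane-2,5-diyl]bis(2,6-dimethoxyphenol) | COc1cc([C@@H]2O[C@@H](c3cc(OC)c(O)c(OC)c3)[C@H](CO[Si](C(C)C)(C(C)C)C(C)C)[C@H]2CO[Si](C(C)C)(C(C)C)C(C)C)cc(OC)c1O
A2 | alternative 1 | oxolane-2,5-diyl bis(vinamidinium) bis(hexafluorophosphate): 3,4-bis{[tri(propan-2-yl)silyl]oxymethyl}oxolane with a 1,3-bis(dimethylamino)trimethinium unit bonded through its central carbon to C2 and to C5, ring configured as in 14 | CN(C)C=C(C=[N+](C)C)[C@@H]1O[C@@H](C(C=[N+](C)C)=CN(C)C)[C@H](CO[Si](C(C)C)(C(C)C)C(C)C)[C@H]1CO[Si](C(C)C)(C(C)C)C(C)C.F[P-](F)(F)(F)(F)F.F[P-](F)(F)(F)(F)F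
A3 | alternative 1 | 1,3-dimethoxyacetone (1,3-dimethoxypropan-2-one) | COCC(=O)COC
A4 | alternative 2 | all-trans 2,5-bis(4-hydroxy-3,5-dimethoxyphenyl)oxolane-3,4-dicarbonyl bis[(4S)-4-benzyl-2-oxo-1,3-oxazolidin-3-yl] imide | COc1cc([C@@H]2O[C@@H](c3cc(OC)c(O)c(OC)c3)[C@H](C(=O)N3[C@@H](Cc4ccccc4)COC3=O)[C@H]2C(=O)N2[C@@H](Cc3ccccc3)COC2=O)cc(OC)c1O
A5 | alternative 2 | (4S)-4-benzyl-3-[(2E)-3-(4-hydroxy-3,5-dimethoxyphenyl)prop-2-enoyl]-1,3-oxazolidin-2-one | COc1cc(/C=C/C(=O)N2[C@@H](Cc3ccccc3)COC2=O)cc(OC)c1O
A6 | alternative 3 | diacetate of the target: [(2R,3S,4S,5R)-2,5-bis(4-hydroxy-3,5-dimethoxyphenyl)oxolane-3,4-diyl]bis(methylene) diacetate | COc1cc([C@@H]2O[C@@H](c3cc(OC)c(O)c(OC)c3)[C@H](COC(C)=O)[C@H]2COC(C)=O)cc(OC)c1O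
A7 | alternative 3 | [(3S,4S)-2,5-dimethoxyoxolane-3,4-diyl]bis(methylene) diacetate (mixture at the acetal carbons) | COC1OC(OC)[C@H](COC(C)=O)[C@H]1COC(C)=O
A8 | alternative 3 | 2,6-dimethoxyphenol | COc1cccc(OC)c1O
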